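**Plan**
- Retrosynthesis: the two MOM acetals on ring A come off last, and ring C of the flavonol is traced back to a 2-aryl-3-nitro-2H-chromene. That chromene is cut at O1–C2 and C3–C4 into a salicylaldehyde (ring A plus C4) and a β-nitrostyrene (ring B plus C2 and C3).
- Enabling feature: C3 of ring C carries oxygen and lies between C2 (bonded to O1 and to the aryl ring) and the C4 carbonyl. A nitro-bearing alkene carbon reproduces this array, since its neighbours can be closed by an oxa-Michael bond on one side and a Henry bond on the other, and the nitro group is later exchanged for the C3 oxygen.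
- Forward, ring A: 2-methoxyresorcinol is MOM-protected, oxygenated para to the methoxy group by C–H borylation and oxidation, and ortho-formylated. Ring B: 4-hydroxybenzaldehyde is prenylated and condensed with nitromethane.
- Rings A and B are bought. Ring C is the only ring made; it closes when the two fragments are joined, is aromatised by alkaline peroxide, and mild acid then frees the 5- and 7-hydroxyls.
- Stereochemistry: the target has no stereocentre. C2 of the chromene arises racemic and becomes sp2 on aromatisation, so nothing needs to be controlled.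

Key step: step 6

Assumption: all chiral intermediates are racemic (diastereomer mixtures where more than one centre is present), so their SMILES carry no stereodescriptors.

**Route**

Step 1
Reactants: 1 2-methoxyresorcinol (2-methoxybenzene-1,3-diol)
Product: 2 2-methoxy-1,3-bis(methoxymethoxy)benzene
Conditions: MOMCl (2.6 equiv), i-Pr2NEt (3.5 equiv), CH2Cl2, 0 °C to rt
Reagents that add atoms: chloromethyl methyl ether, COCCl
Why: Double O-alkylation of the phenols by the reactive α-chloro ether under amine base (Williamson-type acetal protection) should be clean, and the resulting MOM ethers tolerate every basic, oxidative and organometallic step that follows.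

Step 2
Reactants: 2 2-methoxy-1,3-bis(methoxymethoxy)benzene
Product: 4 4-methoxy-3,5-bis(methoxymethoxy)phenol, via pinacol boronate 3 (not isolated)
Conditions: [Ir(OMe)(cod)]2 (1.5 mol %), 4,4'-di-tert-butyl-2,2'-bipyridine (3 mol %), B2pin2 (1.0 equiv), THF, 65 °C; then 2 M NaOH, 30% H2O2, 0 °C to rt
Reagents that add atoms: bis(pinacolato)diboron, CC1(C)OB(OC1(C)C)B1OC(C)(C)C(C)(C)O1 (boron of intermediate 3); hydrogen peroxide, OO (phenol oxygen of 4)
Why: Iridium-catalysed aromatic C–H borylation (Ishiyama–Miyaura–Hartwig) is governed by sterics and should take the only ring hydrogen without an ortho substituent, C5 para to the methoxy group, after which alkaline peroxide oxidises the C–B bond to the phenol by the usual 1,2-aryl shift.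

Step 3
Reactants: 4 4-methoxy-3,5-bis(methoxymethoxy)phenol
Product: 5 2-hydroxy-5-methoxy-4,6-bis(methoxymethoxy)benzaldehyde
Conditions: MgCl2 (anhydrous), Et3N, (CH2O)n, MeCN, reflux; aqueous citric acid work-up
Reagents that add atoms: paraformaldehyde, C=O (formaldehyde unit)
Why: In this magnesium-mediated ortho-formylation (Casnati–Skattebøl reaction) the magnesium phenoxide hydroxymethylates an ortho carbon and a second formaldehyde oxidises the benzylic alkoxide by hydride transfer, the two ortho positions of 4 being equivalent by symmetry so that a single salicylaldehyde should result.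

Step 4
Reactants: 6 4-hydroxybenzaldehyde; 7 prenyl bromide (1-bromo-3-methylbut-2-ene)
Product: 8 4-(3-methylbut-2-enyloxy)benzaldehyde
Conditions: K2CO3, DMF, rt
Reagents that add atoms: none
Why: Williamson ether synthesis in which the phenoxide displaces bromide at the primary allylic carbon (SN2), so the unrearranged prenyl ether is expected.

Step 5
Reactants: 8 4-(3-methylbut-2-enyloxy)benzaldehyde; 9 nitromethane
Product: 10 (E)-1-(3-methylbut-2-enyloxy)-4-(2-nitrovinyl)benzene
Conditions: NH4OAc (0.5 equiv), MeNO2 (solvent), 90 °C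
Reagents that add atoms: none
Why: Henry (nitroaldol) condensation followed by in situ dehydration under ammonium acetate buffering should give the thermodynamically preferred E-nitrostyrene, and the nearly neutral medium spares the prenyl ether.

Step 6
Reactants: 5 2-hydroxy-5-methoxy-4,6-bis(methoxymethoxy)benzaldehyde; 10 (E)-1-(3-methylbut-2-enyloxy)-4-(2-nitrovinyl)benzene
Product: 12 racemic 6-methoxy-5,7-bis(methoxymethoxy)-2-[4-(3-methylbut-2-enyloxy)phenyl]-3-nitro-2H-chromene, via nitrochromanol 11 (not isolated)
Conditions: DABCO (0.5 equiv), MeCN, 4 Å MS, 60 °C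
Reagents that add atoms: none
Why: DABCO deprotonates the one free phenol of 5, the phenoxide adds to the aryl-bearing β-carbon of nitroalkene 10 (oxa-Michael, O1–C2), the resulting nitronate attacks the neighbouring formyl group (intramolecular Henry, C3–C4) to give chromanol 11, and E1cB loss of water delivers the conjugated nitrochromene 12. The closest known reaction type is the amine-promoted oxa-Michael–Henry–dehydration cascade of salicylaldehydes with β-nitrostyrenes to 2-aryl-3-nitro-2H-chromenes, which accepts alkoxy-substituted partners on both sides. The pyran ring closes in a 6-exo-trig mode, the nitronate carbon attacking the exocyclic C=O. C2 is created with no controlling element and is therefore racemic, which is intended because it becomes sp2 in step 7, and the C3 and C4 centres of 11 disappear on dehydration. The required regiochemistry (oxygen to the β-carbon, nitronate carbon to the aldehyde) is fixed by the polarity of the nitroalkene and by the ortho relationship of hydroxyl and formyl groups, while chemoselectivity is secured because the other two ring A oxygens are capped as MOM ethers and the prenyl alkene is not an acceptor. The reversible addition steps should be drawn forward by dehydration to a push–pull nitroalkene conjugated with the trioxygenated ring, with the sieves taking up the water.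

Step 7
Reactants: 12 racemic 6-methoxy-5,7-bis(methoxymethoxy)-2-[4-(3-methylbut-2-enyloxy)phenyl]-3-nitro-2H-chromene
Product: 15 3-hydroxy-6-methoxy-5,7-bis(methoxymethoxy)-2-[4-(3-methylbut-2-enyloxy)phenyl]-4H-chromen-4-one, via nitro epoxide 13 (not isolated), via hydroperoxy ketone 14 (not isolated)
Conditions: 30% H2O2 (excess), 2 M NaOH, THF/H2O, 0 °C to rt; Na2S2O3 quench, then NaH2PO4 to pH 5–6
Reagents that add atoms: hydrogen peroxide, OO
Why: The sequence known for 2-aryl-3-nitro-2H-chromenes under alkaline peroxide should operate: Weitz–Scheffer-type nucleophilic epoxidation of the nitroalkene, opening of the α-nitro epoxide at benzylic C4 by hydroperoxide with loss of nitrite, Kornblum–DeLaMare-type dehydration of the α-hydroperoxy ketone to the 3,4-dione and enolisation through C2–H to the aromatic 3-hydroxy-4-pyranone, while the isolated prenyl alkene is inert to the nucleophilic oxidant and C2 ceases to be a stereocentre.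

Step 8
Reactants: 15 3-hydroxy-6-methoxy-5,7-bis(methoxymethoxy)-2-[4-(3-methylbut-2-enyloxy)phenyl]-4H-chromen-4-one
Product: 16 3,5,7-trihydroxy-6-methoxy-2-[4-(3-methylbut-2-enyloxy)phenyl]-4H-chromen-4-one (3,5,7-trihydroxy-6-methoxy-4'-prenyloxyflavone)
Conditions: HCl (ca. 1 M in MeOH), MeOH/THF, rt to 35 °C, monitored; NaHCO3 quench
Reagents that add atoms: none
Why: Acid-catalysed methanolysis of the two aryl MOM acetals (transacetalisation to dimethoxymethane) should free the 5- and 7-hydroxyls, the peri 5-acetal being especially labile, and dilute acid levelled by methanol at or near room temperature is chosen so that the aryl prenyl ether is not ionised.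

**Compound list**

1 | 2-methoxyresorcinol (2-methoxybenzene-1,3-diol) | COc1c(O)cccc1O | starting material
2 | 2-methoxy-1,3-bis(methoxymethoxy)benzene | COCOc1cccc(OCOC)c1OC | intermediate
3 | 2-[4-methoxy-3,5-bis(methoxymethoxy)phenyl]-4,4,5,5-tetramethyl-1,3,2-dioxaborolane (not isolated) | COCOc1cc(B2OC(C)(C)C(C)(C)O2)cc(OCOC)c1OC | intermediate
4 | 4-methoxy-3,5-bis(methoxymethoxy)phenol | COCOc1cc(O)cc(OCOC)c1OC | intermediate
5 | 2-hydroxy-5-methoxy-4,6-bis(methoxymethoxy)benzaldehyde | COCOc1cc(O)c(C=O)c(OCOC)c1OC | intermediate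
6 | 4-hydroxybenzaldehyde | O=Cc1ccc(O)cc1 | starting material
7 | prenyl bromide (1-bromo-3-methylbut-2-ene) | CC(C)=CCBr | starting material
8 | 4-(3-methylbut-2-enyloxy)benzaldehyde | CC(C)=CCOc1ccc(C=O)cc1 | intermediate
9 | nitromethane | C[N+](=O)[O-] | starting material
10 | (E)-1-(3-methylbut-2-enyloxy)-4-(2-nitrovinyl)benzene | CC(C)=CCOc1ccc(/C=C/[N+](=O)[O-])cc1 | intermediate
11 | 6-methoxy-5,7-bis(methoxymethoxy)-2-[4-(3-methylbut-2-enyloxy)phenyl]-3-nitrochroman-4-ol, racemic diastereomer mixture (not isolated) | COCOc1cc2OC(c3ccc(OCC=C(C)C)cc3)C([N+](=O)[O-])C(O)c2c(OCOC)c1OC | intermediate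
12 | racemic 6-methoxy-5,7-bis(methoxymethoxy)-2-[4-(3-methylbut-2-enyloxy)phenyl]-3-nitro-2H-chromene | COCOc1cc2OC(c3ccc(OCC=C(C)C)cc3)C([N+](=O)[O-])=Cc2c(OCOC)c1OC | intermediate
13 | racemic 3,4-epoxy-6-methoxy-5,7-bis(methoxymethoxy)-2-[4-(3-methylbut-2-enyloxy)phenyl]-3-nitrochromane (not isolated) | COCOc1cc2OC(c3ccc(OCC=C(C)C)cc3)C3([N+](=O)[O-])OC3c2c(OCOC)c1OC | intermediate
14 | racemic 4-hydroperoxy-6-methoxy-5,7-bis(methoxymethoxy)-2-[4-(3-methylbut-2-enyloxy)phenyl]chroman-3-one (not isolated) | COCOc1cc2OC(c3ccc(OCC=C(C)C)cc3)C(=O)C(OO)c2c(OCOC)c1OC | intermediate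
15 | 3-hydroxy-6-methoxy-5,7-bis(methoxymethoxy)-2-[4-(3-methylbut-2-enyloxy)phenyl]-4H-chromen-4-one | COCOc1cc2oc(-c3ccc(OCC=C(C)C)cc3)c(O)c(=O)c2c(OCOC)c1OC | intermediate
16 | 3,5,7-trihydroxy-6-methoxy-2-[4-(3-methylbut-2-enyloxy)phenyl]-4H-chromen-4-one | COc1c(O)cc2oc(-c3ccc(OCC=C(C)C)cc3)c(O)c(=O)c2c1O | target

**Step count**

Total step count: 8. Longest linear sequence: 6 steps (steps 1, 2, 3, 6, 7, 8).

**Steps most likely to fail**

Step 7. The electron-rich flavonolate may be degraded by prolonged contact with excess alkaline peroxide (oxidative cleavage of ring C). Hydroxide may also open the nitro epoxide in place of hydroperoxide, giving an α-ketol that is oxidised only slowly. The fallback separates epoxidation from oxidation and sets out from 12. A short epoxidation with H2O2 and a substoichiometric amount of NaOH in THF/MeOH at −10 to 0 °C is stopped at nitro epoxide 13, which is isolated in this variant. LiBr in DMSO at rt should then open the α-nitro epoxide at C4 with loss of nitrite to racemic 4-bromo-6-methoxy-5,7-bis(methoxymethoxy)-2-[4-(3-methylbut-2-enyloxy)phenyl]chroman-3-one F1, which is not isolated. On addition of NaHCO3 and gentle warming, DMSO oxidises the activated benzylic bromide (Kornblum oxidation) to the 3,4-dione, whose enol is 15. The fallback returns to the route at 15.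

Step 6. The Henry closure onto the electron-rich, doubly ortho-substituted aldehyde may be slow. The reversible oxa-Michael adduct would then revert and the nitrostyrene would be consumed by amine-initiated oligomerisation. The fallback raises the electrophilicity of the formyl carbon and sets out from 5. Condensation with n-butylamine (MgSO4, CH2Cl2) should give the Schiff base 2-[(E)-(butylimino)methyl]-4-methoxy-3,5-bis(methoxymethoxy)phenol F2. Heating F2 with 10 and benzoic acid (20 mol %) in toluene at 80 °C should bring about oxa-Michael addition and nitro-Mannich closure onto the protonated imine. This gives racemic N-butyl-6-methoxy-5,7-bis(methoxymethoxy)-2-[4-(3-methylbut-2-enyloxy)phenyl]-3-nitrochroman-4-amine F3 (not isolated), which loses butylamine by β-elimination. The same O1–C2 and C3–C4 bonds are formed, and the fallback returns to the route at 12.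

Step 8. Acid may ionise the aryl prenyl ether (loss or migration of the prenyl cation) at a rate comparable to cleavage of the slower 7-acetal. The fallback moves the prenyl group to the end and sets out from 6.
- Allyl bromide and K2CO3 in DMF should give 4-(allyloxy)benzaldehyde F4.
- Henry condensation with 9 (NH4OAc, MeNO2, 90 °C) should give (E)-1-(allyloxy)-4-(2-nitrovinyl)benzene F5.
- The DABCO cascade with 5 should pass through 2-(4-allyloxyphenyl)-6-methoxy-5,7-bis(methoxymethoxy)-3-nitrochroman-4-ol F6 (not isolated) to racemic 2-(4-allyloxyphenyl)-6-methoxy-5,7-bis(methoxymethoxy)-3-nitro-2H-chromene F7.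
- Alkaline peroxide should carry F7 through racemic 2-(4-allyloxyphenyl)-3,4-epoxy-6-methoxy-5,7-bis(methoxymethoxy)-3-nitrochromane F8 and racemic 2-(4-allyloxyphenyl)-4-hydroperoxy-6-methoxy-5,7-bis(methoxymethoxy)chroman-3-one F9 (neither isolated) to 2-(4-allyloxyphenyl)-3-hydroxy-6-methoxy-5,7-bis(methoxymethoxy)-4H-chromen-4-one F10.
- Methanolic HCl, to which an allyl aryl ether is inert, should then give 2-(4-allyloxyphenyl)-3,5,7-trihydroxy-6-methoxy-4H-chromen-4-one F11.
- Olefin cross-metathesis of F11 with excess 2-methyl-2-butene (second-generation Grubbs catalyst, CH2Cl2, 40 °C) should convert the allyl ether into the prenyl ether.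

The fallback returns to the route at 16.

**Further compounds**

F1 | step 7 | racemic 4-bromo-6-methoxy-5,7-bis(methoxymethoxy)-2-[4-(3-methylbut-2-enyloxy)phenyl]chroman-3-one | COCOc1cc2OC(c3ccc(OCC=C(C)C)cc3)C(=O)C(Br)c2c(OCOC)c1OC
F2 | step 6 | 2-[(E)-(butylimino)methyl]-4-methoxy-3,5-bis(methoxymethoxy)phenol | CCCC/N=C/c1c(O)cc(OCOC)c(OC)c1OCOC
F3 | step 6 | racemic N-butyl-6-methoxy-5,7-bis(methoxymethoxy)-2-[4-(3-methylbut-2-enyloxy)phenyl]-3-nitrochroman-4-amine | COCOc1cc2OC(c3ccc(OCC=C(C)C)cc3)C([N+](=O)[O-])C(NCCCC)c2c(OCOC)c1OC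
F4 | step 8 | 4-(allyloxy)benzaldehyde | C=CCOc1ccc(C=O)cc1
F5 | step 8 | (E)-1-(allyloxy)-4-(2-nitrovinyl)benzene | C=CCOc1ccc(/C=C/[N+](=O)[O-])cc1
F6 | step 8 | 2-(4-allyloxyphenyl)-6-methoxy-5,7-bis(methoxymethoxy)-3-nitrochroman-4-ol | COCOc1cc2OC(c3ccc(OCC=C)cc3)C([N+](=O)[O-])C(O)c2c(OCOC)c1OC
F7 | step 8 | racemic 2-(4-allyloxyphenyl)-6-methoxy-5,7-bis(methoxymethoxy)-3-nitro-2H-chromene | COCOc1cc2OC(c3ccc(OCC=C)cc3)C([N+](=O)[O-])=Cc2c(OCOC)c1OC
F8 | step 8 | racemic 2-(4-allyloxyphenyl)-3,4-epoxy-6-methoxy-5,7-bis(methoxymethoxy)-3-nitrochromane | COCOc1cc2OC(c3ccc(OCC=C)cc3)C3([N+](=O)[O-])OC3c2c(OCOC)c1OC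
F9 | step 8 | racemic 2-(4-allyloxyphenyl)-4-hydroperoxy-6-methoxy-5,7-bis(methoxymethoxy)chroman-3-one | COCOc1cc2OC(c3ccc(OCC=C)cc3)C(=O)C(OO)c2c(OCOC)c1OC
F10 | step 8 | 2-(4-allyloxyphenyl)-3-hydroxy-6-methoxy-5,7-bis(methoxymethoxy)-4H-chromen-4-one | COCOc1cc2oc(-c3ccc(OCC=C)cc3)c(O)c(=O)c2c(OCOC)c1OC
F11 | step 8 | 2-(4-allyloxyphenyl)-3,5,7-trihydroxy-6-methoxy-4H-chromen-4-one | COc1c(O)cc2oc(-c3ccc(OCC=C)cc3)c(O)c(=O)c2c1O
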